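**Plan**

1. Retrosynthesis: after the C8 furoate and the two silyl ethers are taken off, the α-methylene-γ-butyrolactone is cut at C6–C7 and C11–C12 (the C12–O bond falls with them) in one carbonylative (2+2+1) event. Because C6–C7 is also a bond of the ten-membered ring, this one cut opens both rings to an acyclic allenyl enal.
2. Enabling feature: the lactone ring atoms O–C6–C7–C11–C12 with the exocyclic C13 are exactly an aldehyde C=O (C6), the inner π-bond of a terminal allene (C7=C11=C13) and CO (C12), the three components of a hetero-Pauson–Khand reaction.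
3. The chain is cut further at C11=C13 (formaldehyde), C3–C4 (methyl propiolate), C1–C2 (oxirane) and C8–C9 (allenylboronate plus a silylpropynal); C14 and C15 come from Me3Al and Me2CuLi.
4. Forward order: C8–C9, then C1=C10 with C1–C2, C3–C4, C4–C15, the epoxide, the allene, then lactone and ten-membered ring together, then the furoate.
5. Stereochemistry: C8 by chiral phosphoric acid propargylation, C3 by Zn–ProPhenol alkynylation, C1/C10 by Shi epoxidation (all reagent control). (E)-C1=C10 comes from syn carboalumination and (Z)-C4=C5 from syn cuprate addition. C6 and C7 arise in the key step, cis to each other through the metallacycle and relative to C8 by substrate control.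

Key step: step 13

Remark: carbons are numbered as in germacranes (ring C1–C10; C11, C12, C13 the C(=CH2)C=O unit of the lactone; C14 on C10; C15 on C4). In this numbering the target as drawn is 1R,3S,6S,7R,8R,10R with a (4Z) alkene and a cis-fused lactone.

**Route**

Step 1
Reactants: 1 3-(trimethylsilyl)prop-2-ynal; 2 allenylboronic acid pinacol ester
Product: 3 (3R)-1-(trimethylsilyl)hepta-1,6-diyn-3-ol
Conditions: (R)-3,3′-bis(2,4,6-triisopropylphenyl)-1,1′-binaphthyl-2,2′-diyl hydrogen phosphate (5 mol %), 4 Å molecular sieves, toluene, −20 °C; aq. NaHCO3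
Reagents that add atoms: none
Why: Chiral phosphoric acid-catalysed propargylation of an aldehyde with an allenylboronate (SE2′ through a closed six-membered transition state) should give the homopropargylic alcohol, the (R)-acid being expected to direct attack to the Re face of the formyl group with the alkynyl group in the place an aryl group takes in the usual substrates, which sets C8 as R.

Step 2
Reactants: 3 (3R)-1-(trimethylsilyl)hepta-1,6-diyn-3-ol
Product: 4 triethyl{[(3R)-1-(trimethylsilyl)hepta-1,6-diyn-3-yl]oxy}silane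
Conditions: Et3SiCl, imidazole, CH2Cl2, 0 °C
Reagents that add atoms: chlorotriethylsilane, CC[Si](Cl)(CC)CC
Why: Standard silyl ether formation protects the C8 hydroxyl for the organometallic steps with a group that can later be removed in the presence of a tert-butyldimethylsilyl ether.

Step 3
Reactants: 4 triethyl{[(3R)-1-(trimethylsilyl)hepta-1,6-diyn-3-yl]oxy}silane; 5 oxirane
Product: 8 (3E,6R)-4-methyl-6-(triethylsilyloxy)-8-(trimethylsilyl)oct-3-en-7-yn-1-ol, via alkenylalane 6 (not isolated), via lithium alkenylaluminate 7 (not isolated)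
Conditions: Me3Al (2 equiv), Cp2ZrCl2 (0.2 equiv), CH2Cl2, 0 °C → rt; excess Me3Al removed in vacuo; n-BuLi, THF/hexane, −78 → 0 °C; oxirane, 0 °C → rt; aq. Rochelle salt
Reagents that add atoms: trimethylaluminium, C[Al](C)C
Why: Zirconium-catalysed carboalumination (Negishi) adds methyl and aluminium syn across the terminal alkyne only, methyl to the inner carbon, and the derived aluminate opens oxirane with retention at the alkenyl carbon, so the trisubstituted C1=C10 alkene should form as the E isomer while the hindered silylalkyne is left alone.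

Step 4
Reactants: 8 (3E,6R)-4-methyl-6-(triethylsilyloxy)-8-(trimethylsilyl)oct-3-en-7-yn-1-ol
Product: 9 (3E,6R)-4-methyl-6-(triethylsilyloxy)-8-(trimethylsilyl)oct-3-en-7-ynal
Conditions: Dess–Martin periodinane, NaHCO3, CH2Cl2, 0 °C; used at once
Reagents that add atoms: none
Why: Buffered Dess–Martin oxidation is a mild, non-basic way to a β,γ-unsaturated aldehyde, which is taken on crude so that the alkene does not move into conjugation.

Step 5
Reactants: 9 (3E,6R)-4-methyl-6-(triethylsilyloxy)-8-(trimethylsilyl)oct-3-en-7-ynal; 10 methyl propiolate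
Product: 11 methyl (4S,6E,9R)-4-hydroxy-7-methyl-9-(triethylsilyloxy)-11-(trimethylsilyl)undec-6-ene-2,10-diynoate
Conditions: Me2Zn (3 equiv), (R,R)-2,6-bis{[2-(hydroxydiphenylmethyl)pyrrolidin-1-yl]methyl}-4-methylphenol (20 mol %), Ph3PO (40 mol %), toluene, 4 °C; aq. NH4Cl
Reagents that add atoms: none
Why: Zinc–ProPhenol asymmetric alkynylation of an aldehyde with methyl propiolate, in which the dinuclear zinc complex holds alkynylzinc and aldehyde together and the (R,R)-ligand is expected to deliver the alkynyl group to the face that gives the (S)-carbinol at C3; the nearly neutral zinc alkoxide medium is chosen to spare the β,γ-unsaturated aldehyde.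

Step 6
Reactants: 11 methyl (4S,6E,9R)-4-hydroxy-7-methyl-9-(triethylsilyloxy)-11-(trimethylsilyl)undec-6-ene-2,10-diynoate
Product: 12 methyl (4S,6E,9R)-4-(tert-butyldimethylsilyloxy)-7-methyl-9-(triethylsilyloxy)-11-(trimethylsilyl)undec-6-ene-2,10-diynoate
Conditions: t-BuMe2SiCl, imidazole, DMF, rt
Reagents that add atoms: tert-butyldimethylsilyl chloride, CC(C)(C)[Si](C)(C)Cl
Why: Standard silylation caps the C3 hydroxyl, which must stay masked until the lactone exists because a free γ-hydroxy (Z)-enal would close to a lactol and aromatise to a furan.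

Step 7
Reactants: 12 methyl (4S,6E,9R)-4-(tert-butyldimethylsilyloxy)-7-methyl-9-(triethylsilyloxy)-11-(trimethylsilyl)undec-6-ene-2,10-diynoate
Product: 13 methyl (2Z,4S,6E,9R)-4-(tert-butyldimethylsilyloxy)-3,7-dimethyl-9-(triethylsilyloxy)-11-(trimethylsilyl)undeca-2,6-dien-10-ynoate
Conditions: Me2CuLi (from CuI and 2 MeLi, 1.5 equiv), THF, −78 °C; MeOH then aq. NH4Cl at −78 °C
Reagents that add atoms: lithium dimethylcuprate, [Li+].C[Cu-]C
Why: Conjugate addition of a lithium dialkylcuprate to an alkynoate is a syn carbocupration, and protonation at −78 °C before the adduct can isomerise should give the (Z)-enoate with C3 and the ester carbon cis, the geometry of the C4=C5 bond of the target.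

Step 8
Reactants: 13 methyl (2Z,4S,6E,9R)-4-(tert-butyldimethylsilyloxy)-3,7-dimethyl-9-(triethylsilyloxy)-11-(trimethylsilyl)undeca-2,6-dien-10-ynoate
Product: 14 methyl (2Z,4S)-4-(tert-butyldimethylsilyloxy)-3-methyl-5-{(2R,3R)-3-methyl-3-[(2R)-2-(triethylsilyloxy)-4-(trimethylsilyl)but-3-yn-1-yl]oxiran-2-yl}pent-2-enoate
Conditions: 1,2:4,5-di-O-isopropylidene-β-D-erythro-hexo-2,3-diulo-2,6-pyranose (D-fructose-derived Shi ketone, 0.3 equiv), 2KHSO5·KHSO4·K2SO4, K2CO3, Bu4NHSO4, MeCN/CH2(OMe)2/aq. Na2B4O7 buffer (pH 10.5), 0 °C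
Reagents that add atoms: potassium peroxymonosulfate, [K+].[O-]S(=O)(=O)OO
Why: Shi asymmetric epoxidation, in which the chiral dioxirane attacks the only electron-rich alkene through the spiro transition state that gives the (R,R)-epoxide from (E)-trisubstituted alkenes of this shape (reagent control over C1 and C10), while the enoate and the alkyne are too electron-poor to react.

Step 9
Reactants: 14 methyl (2Z,4S)-4-(tert-butyldimethylsilyloxy)-3-methyl-5-{(2R,3R)-3-methyl-3-[(2R)-2-(triethylsilyloxy)-4-(trimethylsilyl)but-3-yn-1-yl]oxiran-2-yl}pent-2-enoate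
Product: 15 methyl (2Z,4S)-4-(tert-butyldimethylsilyloxy)-3-methyl-5-{(2R,3R)-3-methyl-3-[(2R)-2-(triethylsilyloxy)but-3-yn-1-yl]oxiran-2-yl}pent-2-enoate
Conditions: K2CO3, MeOH, 0 °C → rt
Reagents that add atoms: none
Why: Methanolysis of the C(sp)–Si bond frees the terminal alkyne, and since the ester is a methyl ester, methoxide exchange cannot alter it.

Step 10
Reactants: 15 methyl (2Z,4S)-4-(tert-butyldimethylsilyloxy)-3-methyl-5-{(2R,3R)-3-methyl-3-[(2R)-2-(triethylsilyloxy)but-3-yn-1-yl]oxiran-2-yl}pent-2-enoate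
Product: 17 methyl (2Z,4S)-4-(tert-butyldimethylsilyloxy)-3-methyl-5-{(2R,3R)-3-methyl-3-[(2R)-2-(triethylsilyloxy)penta-3,4-dien-1-yl]oxiran-2-yl}pent-2-enoate, via Mannich base 16 (not isolated)
Conditions: (CH2O)n, CuI (0.5 equiv), (c-C6H11)2NH, 1,4-dioxane, reflux
Reagents that add atoms: paraformaldehyde (as formaldehyde), C=O
Why: Crabbé homologation, in which the copper acetylide and the iminium ion from formaldehyde and dicyclohexylamine give Mannich base 16, which loses the imine by copper-assisted 1,5-hydride transfer to leave the terminal allene without touching C8.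

Step 11
Reactants: 17 methyl (2Z,4S)-4-(tert-butyldimethylsilyloxy)-3-methyl-5-{(2R,3R)-3-methyl-3-[(2R)-2-(triethylsilyloxy)penta-3,4-dien-1-yl]oxiran-2-yl}pent-2-enoate
Product: 18 (2Z,4S)-4-(tert-butyldimethylsilyloxy)-3-methyl-5-{(2R,3R)-3-methyl-3-[(2R)-2-(triethylsilyloxy)penta-3,4-dien-1-yl]oxiran-2-yl}pent-2-en-1-ol
Conditions: i-Bu2AlH (2.5 equiv), CH2Cl2, −78 °C; aq. Rochelle salt
Reagents that add atoms: none
Why: 1,2-Reduction of an enoate by diisobutylaluminium hydride at low temperature gives the allylic alcohol with the alkene geometry kept, and the trisubstituted epoxide and the allene are inert at −78 °C.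

Step 12
Reactants: 18 (2Z,4S)-4-(tert-butyldimethylsilyloxy)-3-methyl-5-{(2R,3R)-3-methyl-3-[(2R)-2-(triethylsilyloxy)penta-3,4-dien-1-yl]oxiran-2-yl}pent-2-en-1-ol
Product: 19 (2Z,4S)-4-(tert-butyldimethylsilyloxy)-3-methyl-5-{(2R,3R)-3-methyl-3-[(2R)-2-(triethylsilyloxy)penta-3,4-dien-1-yl]oxiran-2-yl}pent-2-enal
Conditions: Dess–Martin periodinane, NaHCO3, CH2Cl2, 0 °C; used at once
Reagents that add atoms: none
Why: Buffered Dess–Martin oxidation of the allylic alcohol should give the (Z)-enal without Z-to-E isomerisation, and the C3 silyl ether prevents lactol formation.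

Step 13
Reactants: 19 (2Z,4S)-4-(tert-butyldimethylsilyloxy)-3-methyl-5-{(2R,3R)-3-methyl-3-[(2R)-2-(triethylsilyloxy)penta-3,4-dien-1-yl]oxiran-2-yl}pent-2-enal
Product: 21 (4Z)-3β-(tert-butyldimethylsilyloxy)-1β,10α-epoxy-8β-(triethylsilyloxy)germacra-4,11(13)-dien-12,6β-olide, via oxamolybdacyclopentane 20 (not isolated)
Conditions: Mo(CO)6 (1.2 equiv), Me2SO (10 equiv), toluene, 100 °C, 19 added by syringe pump to a final 2 mM, Ar
Reagents that add atoms: molybdenum hexacarbonyl (source of carbon monoxide), [Mo].[C-]#[O+].[C-]#[O+].[C-]#[O+].[C-]#[O+].[C-]#[O+].[C-]#[O+]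
Why: Proposed new method: the closest known reaction type is the molybdenum-mediated hetero-Pauson–Khand cyclocarbonylation of allenyl aldehydes, so far used to close five- and six-membered carbocycles beside the lactone, and its use for a ten-membered ring is argued from the mechanism, in which a zerovalent Mo(CO)3 fragment freed by Me2SO binds the C6 formyl group and the inner C7=C11 π-bond of the allene, oxidative cyclisation forms the C6–C7 bond and gives oxamolybdacyclopentane 20 (divalent molybdenum), CO inserts into the Mo–C11 bond to form C11–C12, and reductive elimination joins C12 to the oxygen on C6. The ten-membered carbocycle closes in the oxidative cyclisation by C6–C7 bond formation, exo with respect to both π-bonds (the carbonyl oxygen and C11 stay outside the carbocycle), and the five-membered lactone closes by C–O reductive elimination from the acyl molybdacycle, being overall a (2+2+1) adduct of C6=O, C7=C11 and CO. C6 and C7 are set together: the two π-bonds react side by side on one metal, so the chain leaves them on the same face and the lactone should be cis-fused, and the face of the allene is chosen by the C8 centre, whose silyloxy group should lie anti to the forming C6–C7 bond while C9 turns toward the aldehyde, which places H7 and H8 on the same face of the new ring as in 25. The step needs ring closure to outrun oligomerisation, which slow addition to a dilute solution and the two rigid elements of the chain, the (Z)-C4=C5 alkene and the trans-epoxide, are meant to secure. It needs reaction at the inner and not the terminal π-bond of the allene, the mode molybdenum shows with monosubstituted allenes in the known small-ring cases, and reaction of the enal through C=O only, which the β,β-disubstituted and oxygen-flanked C4=C5 bond should ensure. The epoxide, both silyl ethers and the exocyclic alkene of the product are expected to survive these neutral conditions.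

Step 14
Reactants: 21 (4Z)-3β-(tert-butyldimethylsilyloxy)-1β,10α-epoxy-8β-(triethylsilyloxy)germacra-4,11(13)-dien-12,6β-olide
Product: 22 (4Z)-3β-(tert-butyldimethylsilyloxy)-1β,10α-epoxy-8β-hydroxygermacra-4,11(13)-dien-12,6β-olide
Conditions: HF·pyridine, pyridine, THF, 0 °C
Reagents that add atoms: none
Why: Fluoride-mediated desilylation, in which the triethylsilyl ether should be cleaved much faster than the tert-butyldimethylsilyl ether and the pyridine buffer protects the epoxide.

Step 15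
Reactants: 22 (4Z)-3β-(tert-butyldimethylsilyloxy)-1β,10α-epoxy-8β-hydroxygermacra-4,11(13)-dien-12,6β-olide; 23 furan-3-carbonyl chloride
Product: 24 (4Z)-3β-(tert-butyldimethylsilyloxy)-1β,10α-epoxy-8β-(furan-3-carbonyloxy)germacra-4,11(13)-dien-12,6β-olide
Conditions: pyridine, 4-(dimethylamino)pyridine (0.1 equiv), CH2Cl2, 0 °C → rt
Reagents that add atoms: none
Why: Acylation of the only free hydroxyl with an acid chloride under nucleophilic catalysis leaves the C8–O bond intact, so C8 keeps its configuration.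

Step 16
Reactants: 24 (4Z)-3β-(tert-butyldimethylsilyloxy)-1β,10α-epoxy-8β-(furan-3-carbonyloxy)germacra-4,11(13)-dien-12,6β-olide
Product: 25 (4Z)-1β,10α-epoxy-8β-(furan-3-carbonyloxy)-3β-hydroxygermacra-4,11(13)-dien-12,6β-olide (CNP0390850.1)
Conditions: HF·pyridine, pyridine, THF, 0 °C → rt
Reagents that add atoms: none
Why: Buffered fluoride cleavage of the allylic silyl ether, of the kind used for late desilylation next to a trisubstituted epoxide, should free the C3 hydroxyl without touching the ester, the epoxide or the α-methylene lactone.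

**Compound list**

1 | 3-(trimethylsilyl)prop-2-ynal | C[Si](C)(C)C#CC=O | starting material
2 | allenylboronic acid pinacol ester (4,4,5,5-tetramethyl-2-(propa-1,2-dien-1-yl)-1,3,2-dioxaborolane) | C=C=CB1OC(C)(C)C(C)(C)O1 | starting material
3 | (3R)-1-(trimethylsilyl)hepta-1,6-diyn-3-ol | C#CC[C@@H](O)C#C[Si](C)(C)C | intermediate
4 | triethyl{[(3R)-1-(trimethylsilyl)hepta-1,6-diyn-3-yl]oxy}silane | C#CC[C@@H](O[Si](CC)(CC)CC)C#C[Si](C)(C)C | intermediate
5 | oxirane | C1CO1 | starting material
6 | dimethyl[(1E,4R)-2-methyl-4-(triethylsilyloxy)-6-(trimethylsilyl)hex-1-en-5-yn-1-yl]alane | C[Al](C)/C=C(\C)C[C@@H](O[Si](CC)(CC)CC)C#C[Si](C)(C)C | intermediate (not isolated)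
7 | lithium butyl(dimethyl)[(1E,4R)-2-methyl-4-(triethylsilyloxy)-6-(trimethylsilyl)hex-1-en-5-yn-1-yl]aluminate | [Li+].CCCC[Al-](C)(C)/C=C(\C)C[C@@H](O[Si](CC)(CC)CC)C#C[Si](C)(C)C | intermediate (not isolated)
8 | (3E,6R)-4-methyl-6-(triethylsilyloxy)-8-(trimethylsilyl)oct-3-en-7-yn-1-ol | OCC/C=C(\C)C[C@@H](O[Si](CC)(CC)CC)C#C[Si](C)(C)C | intermediate
9 | (3E,6R)-4-methyl-6-(triethylsilyloxy)-8-(trimethylsilyl)oct-3-en-7-ynal | O=CC/C=C(\C)C[C@@H](O[Si](CC)(CC)CC)C#C[Si](C)(C)C | intermediate
10 | methyl propiolate | C#CC(=O)OC | starting material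
11 | methyl (4S,6E,9R)-4-hydroxy-7-methyl-9-(triethylsilyloxy)-11-(trimethylsilyl)undec-6-ene-2,10-diynoate | COC(=O)C#C[C@@H](O)C/C=C(\C)C[C@@H](O[Si](CC)(CC)CC)C#C[Si](C)(C)C | intermediate
12 | methyl (4S,6E,9R)-4-(tert-butyldimethylsilyloxy)-7-methyl-9-(triethylsilyloxy)-11-(trimethylsilyl)undec-6-ene-2,10-diynoate | COC(=O)C#C[C@@H](O[Si](C)(C)C(C)(C)C)C/C=C(\C)C[C@@H](O[Si](CC)(CC)CC)C#C[Si](C)(C)C | intermediate
13 | methyl (2Z,4S,6E,9R)-4-(tert-butyldimethylsilyloxy)-3,7-dimethyl-9-(triethylsilyloxy)-11-(trimethylsilyl)undeca-2,6-dien-10-ynoate | COC(=O)/C=C(/C)[C@@H](O[Si](C)(C)C(C)(C)C)C/C=C(\C)C[C@@H](O[Si](CC)(CC)CC)C#C[Si](C)(C)C | intermediate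
14 | methyl (2Z,4S)-4-(tert-butyldimethylsilyloxy)-3-methyl-5-{(2R,3R)-3-methyl-3-[(2R)-2-(triethylsilyloxy)-4-(trimethylsilyl)but-3-yn-1-yl]oxiran-2-yl}pent-2-enoate | COC(=O)/C=C(/C)[C@@H](O[Si](C)(C)C(C)(C)C)C[C@H]1O[C@]1(C)C[C@@H](O[Si](CC)(CC)CC)C#C[Si](C)(C)C | intermediate
15 | methyl (2Z,4S)-4-(tert-butyldimethylsilyloxy)-3-methyl-5-{(2R,3R)-3-methyl-3-[(2R)-2-(triethylsilyloxy)but-3-yn-1-yl]oxiran-2-yl}pent-2-enoate | COC(=O)/C=C(/C)[C@@H](O[Si](C)(C)C(C)(C)C)C[C@H]1O[C@]1(C)C[C@@H](O[Si](CC)(CC)CC)C#C | intermediate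
16 | methyl (2Z,4S)-4-(tert-butyldimethylsilyloxy)-5-{(2R,3R)-3-[(2R)-5-(dicyclohexylamino)-2-(triethylsilyloxy)pent-3-yn-1-yl]-3-methyloxiran-2-yl}-3-methylpent-2-enoate | COC(=O)/C=C(/C)[C@@H](O[Si](C)(C)C(C)(C)C)C[C@H]1O[C@]1(C)C[C@@H](O[Si](CC)(CC)CC)C#CCN(C1CCCCC1)C1CCCCC1 | intermediate (not isolated)
17 | methyl (2Z,4S)-4-(tert-butyldimethylsilyloxy)-3-methyl-5-{(2R,3R)-3-methyl-3-[(2R)-2-(triethylsilyloxy)penta-3,4-dien-1-yl]oxiran-2-yl}pent-2-enoate | COC(=O)/C=C(/C)[C@@H](O[Si](C)(C)C(C)(C)C)C[C@H]1O[C@]1(C)C[C@@H](O[Si](CC)(CC)CC)C=C=C | intermediate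
18 | (2Z,4S)-4-(tert-butyldimethylsilyloxy)-3-methyl-5-{(2R,3R)-3-methyl-3-[(2R)-2-(triethylsilyloxy)penta-3,4-dien-1-yl]oxiran-2-yl}pent-2-en-1-ol | OC/C=C(/C)[C@@H](O[Si](C)(C)C(C)(C)C)C[C@H]1O[C@]1(C)C[C@@H](O[Si](CC)(CC)CC)C=C=C | intermediate
19 | (2Z,4S)-4-(tert-butyldimethylsilyloxy)-3-methyl-5-{(2R,3R)-3-methyl-3-[(2R)-2-(triethylsilyloxy)penta-3,4-dien-1-yl]oxiran-2-yl}pent-2-enal | O=C/C=C(/C)[C@@H](O[Si](C)(C)C(C)(C)C)C[C@H]1O[C@]1(C)C[C@@H](O[Si](CC)(CC)CC)C=C=C | intermediate
20 | tricarbonyl oxamolybdacyclopentane (divalent molybdenum; Mo bound to the C6 oxygen and to C11, C6–C7 bond formed, exocyclic C11=C13) | C=C1[Mo]O[C@H]2/C=C(/C)[C@@H](O[Si](C)(C)C(C)(C)C)C[C@H]3O[C@]3(C)C[C@@H](O[Si](CC)(CC)CC)[C@@H]12.[C-]#[O+].[C-]#[O+].[C-]#[O+] | intermediate (not isolated)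
21 | (4Z)-3β-(tert-butyldimethylsilyloxy)-1β,10α-epoxy-8β-(triethylsilyloxy)germacra-4,11(13)-dien-12,6β-olide (1R,3S,6S,7S,8R,10R; C7 reads S only because the silyloxy branch on C8 outranks the lactone oxygen branch; cis-fused lactone) | C=C1C(=O)O[C@H]2/C=C(/C)[C@@H](O[Si](C)(C)C(C)(C)C)C[C@H]3O[C@]3(C)C[C@@H](O[Si](CC)(CC)CC)[C@@H]12 | intermediate
22 | (4Z)-3β-(tert-butyldimethylsilyloxy)-1β,10α-epoxy-8β-hydroxygermacra-4,11(13)-dien-12,6β-olide (1R,3S,6S,7R,8R,10R) | C=C1C(=O)O[C@H]2/C=C(/C)[C@@H](O[Si](C)(C)C(C)(C)C)C[C@H]3O[C@]3(C)C[C@@H](O)[C@@H]12 | intermediate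
23 | furan-3-carbonyl chloride | O=C(Cl)c1ccoc1 | starting material
24 | (4Z)-3β-(tert-butyldimethylsilyloxy)-1β,10α-epoxy-8β-(furan-3-carbonyloxy)germacra-4,11(13)-dien-12,6β-olide (1R,3S,6S,7R,8R,10R) | C=C1C(=O)O[C@H]2/C=C(/C)[C@@H](O[Si](C)(C)C(C)(C)C)C[C@H]3O[C@]3(C)C[C@@H](OC(=O)c3ccoc3)[C@@H]12 | intermediate
25 | (4Z)-1β,10α-epoxy-8β-(furan-3-carbonyloxy)-3β-hydroxygermacra-4,11(13)-dien-12,6β-olide (1R,3S,6S,7R,8R,10R; CNP0390850.1) | C=C1C(=O)O[C@H]2/C=C(/C)[C@@H](O)C[C@H]3O[C@]3(C)C[C@@H](OC(=O)c3ccoc3)[C@@H]12 | target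

Total step count: 16
Longest linear sequence: 16 steps (1 → 25)

**Steps most likely to fail**

Step 13 (proposed new method). What may go wrong: oligomerisation instead of ring closure, reaction at the terminal allene π-bond, poor facial selectivity at C7 relative to C8, or loss of the epoxide oxygen to low-valent molybdenum.

Step 5. What may go wrong: migration of the β,γ-double bond into conjugation with the aldehyde, aldol self-condensation, or low enantioselectivity with an unbranched aldehyde. The fallback takes C3 from the chiral pool and sets out from 4. Aluminate 7, made as in step 3, is treated with (S)-2-[(4-methoxybenzyloxy)methyl]oxirane in place of oxirane to give the secondary alcohol F1. t-BuMe2SiCl/imidazole gives the silyl ether F2, DDQ in CH2Cl2/pH 7 buffer gives the primary alcohol F3, and Dess–Martin oxidation gives the α-silyloxy aldehyde F4. CBr4/PPh3 gives the dibromoalkene F5, and n-BuLi (2 equiv, THF, −78 °C) followed by ClCO2Me (Corey–Fuchs alkynylation with carboxylation of the lithium acetylide) comes back to the route at 12.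

Step 10. What may go wrong: opening or rearrangement of the trisubstituted epoxide, or loss of a silyl group, under the hot copper/amine conditions. The fallback changes the order so that the allene is made before any epoxide is present and the epoxide is put in last, on the ring; it sets out from 13. K2CO3/MeOH gives the terminal alkyne F6, and Crabbé homologation as in step 10 gives, through the Mannich base F7, the allene F8. i-Bu2AlH gives the allylic alcohol F9, Dess–Martin oxidation gives the enal F10, and the conditions of step 13 should give the dienolide F11. m-Chloroperbenzoic acid (NaHCO3, CH2Cl2, 0 °C) should then epoxidise only the electron-rich C1=C10 bond, from its exposed face in the conformer that holds C14 on the face of the C8 oxygen, and come back to the route at 21. This last epoxidation is substrate-controlled, which is the price of the fallback.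

**Further compounds**

F1 | step 5 | (2S,4E,7R)-1-(4-methoxybenzyloxy)-5-methyl-7-(triethylsilyloxy)-9-(trimethylsilyl)non-4-en-8-yn-2-ol | COc1ccc(COC[C@@H](O)C/C=C(\C)C[C@@H](O[Si](CC)(CC)CC)C#C[Si](C)(C)C)cc1
F2 | step 5 | tert-butyldimethylsilyl ether of F1 | COc1ccc(COC[C@@H](O[Si](C)(C)C(C)(C)C)C/C=C(\C)C[C@@H](O[Si](CC)(CC)CC)C#C[Si](C)(C)C)cc1
F3 | step 5 | (2S,4E,7R)-2-(tert-butyldimethylsilyloxy)-5-methyl-7-(triethylsilyloxy)-9-(trimethylsilyl)non-4-en-8-yn-1-ol | OC[C@@H](O[Si](C)(C)C(C)(C)C)C/C=C(\C)C[C@@H](O[Si](CC)(CC)CC)C#C[Si](C)(C)C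
F4 | step 5 | (2S,4E,7R)-2-(tert-butyldimethylsilyloxy)-5-methyl-7-(triethylsilyloxy)-9-(trimethylsilyl)non-4-en-8-ynal | O=C[C@@H](O[Si](C)(C)C(C)(C)C)C/C=C(\C)C[C@@H](O[Si](CC)(CC)CC)C#C[Si](C)(C)C
F5 | step 5 | (3S,5E,8R)-1,1-dibromo-3-(tert-butyldimethylsilyloxy)-6-methyl-8-(triethylsilyloxy)-10-(trimethylsilyl)deca-1,5-dien-9-yne | BrC(Br)=C[C@@H](O[Si](C)(C)C(C)(C)C)C/C=C(\C)C[C@@H](O[Si](CC)(CC)CC)C#C[Si](C)(C)C
F6 | step 10 | methyl (2Z,4S,6E,9R)-4-(tert-butyldimethylsilyloxy)-3,7-dimethyl-9-(triethylsilyloxy)undeca-2,6-dien-10-ynoate | COC(=O)/C=C(/C)[C@@H](O[Si](C)(C)C(C)(C)C)C/C=C(\C)C[C@@H](O[Si](CC)(CC)CC)C#C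
F7 | step 10 | methyl (2Z,4S,6E,9R)-4-(tert-butyldimethylsilyloxy)-12-(dicyclohexylamino)-3,7-dimethyl-9-(triethylsilyloxy)dodeca-2,6-dien-10-ynoate | COC(=O)/C=C(/C)[C@@H](O[Si](C)(C)C(C)(C)C)C/C=C(\C)C[C@@H](O[Si](CC)(CC)CC)C#CCN(C1CCCCC1)C1CCCCC1
F8 | step 10 | methyl (2Z,4S,6E,9R)-4-(tert-butyldimethylsilyloxy)-3,7-dimethyl-9-(triethylsilyloxy)dodeca-2,6,10,11-tetraenoate | COC(=O)/C=C(/C)[C@@H](O[Si](C)(C)C(C)(C)C)C/C=C(\C)C[C@@H](O[Si](CC)(CC)CC)C=C=C
F9 | step 10 | (2Z,4S,6E,9R)-4-(tert-butyldimethylsilyloxy)-3,7-dimethyl-9-(triethylsilyloxy)dodeca-2,6,10,11-tetraen-1-ol | OC/C=C(/C)[C@@H](O[Si](C)(C)C(C)(C)C)C/C=C(\C)C[C@@H](O[Si](CC)(CC)CC)C=C=C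
F10 | step 10 | (2Z,4S,6E,9R)-4-(tert-butyldimethylsilyloxy)-3,7-dimethyl-9-(triethylsilyloxy)dodeca-2,6,10,11-tetraenal | O=C/C=C(/C)[C@@H](O[Si](C)(C)C(C)(C)C)C/C=C(\C)C[C@@H](O[Si](CC)(CC)CC)C=C=C
F11 | step 10 | (1(10)E,4Z)-3β-(tert-butyldimethylsilyloxy)-8β-(triethylsilyloxy)germacra-1(10),4,11(13)-trien-12,6β-olide | C=C1C(=O)O[C@H]2/C=C(/C)[C@@H](O[Si](C)(C)C(C)(C)C)C/C=C(\C)C[C@@H](O[Si](CC)(CC)CC)[C@@H]12
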